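The two C4–aryl bonds are the disconnection on which the route rests. C4 and C4' of the two lactone rings are benzylic methines, each β to a lactone carbonyl (C2, C2') and each bearing a 4-hydroxyphenyl group cis to the C3–C3' bond. One 8-aminoquinoline-directed, palladium-catalysed C(sp3)–H arylation puts both anisyl groups on the two benzylic methylenes of a pseudo-meso 2-(2,4,6-trimethoxybenzyl)-3-(pentamethoxybenzyl)succinic bis(quinolin-8-yl)amide, with C3 and C3' dictating C4 and C4'. The precursor comes from Stobbe condensation, asymmetric hydrogenation, cis-selective lactone hydrogenation and imide aminolysis. One BBr3 operation then frees the phenols, which close both lactones with loss of the auxiliaries.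

Key step: step 13

Assumption: atom labels follow the target (C2–C4 and ring A for the 5,7-dihydroxy half, C2'–C4' and ring B for the tetrahydroxy half); the target is read as (3R,4S,3'S,4'R) with both lactone rings 3,4-cis, and 24 and 28 carry exactly these centres; in step 2 the ligand enantiomer that gives the (R)-acid is used, taken to be (S,S)-Et-DuPhos by analogy with related itaconate half-esters, its mirror image being used instead if a test hydrogenation shows the opposite sense.

Step 1
Reactants: 1 2,4,6-trimethoxybenzaldehyde; 2 diethyl succinate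
Product: 4 (E)-3-(ethoxycarbonyl)-4-(2,4,6-trimethoxyphenyl)but-3-enoic acid, via paraconic ester 3 (not isolated)
Conditions: KOtBu (1.3 equiv), tBuOH, reflux; then aq. HCl
Reagents that add atoms: none
Why: Stobbe condensation: the succinate enolate adds to the non-enolisable aldehyde, the alkoxide closes paraconic ester 3, and irreversible base-induced ring opening (E1cB) gives the half-ester carboxylate with the aryl group trans to the ester, which drives the reaction even with this electron-rich aldehyde.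

Step 2
Reactants: 4 (E)-3-(ethoxycarbonyl)-4-(2,4,6-trimethoxyphenyl)but-3-enoic acid
Product: 5 (R)-3-(ethoxycarbonyl)-4-(2,4,6-trimethoxyphenyl)butanoic acid
Conditions: [Rh(cod)((S,S)-Et-DuPhos)]BF4 (1 mol%), NaOMe (10 mol%), H2 (5 bar), MeOH, 25 °C
Reagents that add atoms: none
Why: Rhodium–bisphospholane asymmetric hydrogenation of a Stobbe-derived itaconate half-ester: the carboxylate and the alkene chelate the metal and the C2-symmetric ligand selects the alkene face, which sets the centre that becomes C3 of the target as (R).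

Step 3
Reactants: 5 (R)-3-(ethoxycarbonyl)-4-(2,4,6-trimethoxyphenyl)butanoic acid
Product: 7 (R)-4-(2,4,6-trimethoxybenzyl)dihydrofuran-2(3H)-one, via hydroxy acid 6 (not isolated)
Conditions: LiBH4 (3 equiv), THF, 0 → 25 °C; then 2 M HCl, 25 °C
Reagents that add atoms: none
Why: Chemoselective borohydride reduction: LiBH4 first turns the acid into its unreactive lithium carboxylate and reduces only the ester, and acidification closes the γ-lactone from hydroxy acid 6 (acid-catalysed lactonisation) without touching the stereocentre.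

Step 4
Reactants: 8 2,6-dimethoxy-1,4-benzoquinone
Product: 9 3,5-dimethoxybenzene-1,2,4-triyl triacetate
Conditions: Ac2O, H2SO4 (cat.), 25 → 40 °C
Reagents that add atoms: acetic anhydride, CC(=O)OC(C)=O
Why: Thiele–Winter acetoxylation: acid-activated conjugate addition of acetate to one of the two equivalent free ring positions of the quinone, followed by enolisation and O-acetylation, gives the fully oxygenated benzene with a single remaining C–H.

Step 5
Reactants: 9 3,5-dimethoxybenzene-1,2,4-triyl triacetate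
Product: 11 pentamethoxybenzene, via triol 10 (not isolated)
Conditions: NaOH (aq.), Me2SO4, Na2S2O4 (cat.), acetone, N2, 0 °C → reflux
Reagents that add atoms: dimethyl sulfate, COS(=O)(=O)OC
Why: Saponification of the three aryl acetates and Williamson O-methylation of the phenoxides of 10 in the same flask, with dithionite and inert gas protecting the oxidisable triol.

Step 6
Reactants: 11 pentamethoxybenzene
Product: 13 2,3,4,5,6-pentamethoxybenzaldehyde, via aryllithium 12 (not isolated)
Conditions: nBuLi, TMEDA, THF, 0 °C; DMF, −78 → 0 °C; aq. HCl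
Reagents that add atoms: N,N-dimethylformamide, CN(C)C=O
Why: Directed ortho-lithiation at the only ring C–H, which is flanked by two methoxy groups, and formylation of aryllithium 12 with DMF (Bouveault-type aldehyde synthesis).

Step 7
Reactants: 7 (R)-4-(2,4,6-trimethoxybenzyl)dihydrofuran-2(3H)-one; 13 2,3,4,5,6-pentamethoxybenzaldehyde
Product: 15 (4R)-3-[hydroxy(pentamethoxyphenyl)methyl]-4-(2,4,6-trimethoxybenzyl)dihydrofuran-2(3H)-one (diastereomer mixture), via lithium enolate 14 (not isolated)
Conditions: LiN(iPr)2, THF, −78 °C; 13; AcOH, −78 °C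
Reagents that add atoms: none
Why: Aldol addition of the kinetic lithium enolate 14 (only the C3 methylene is acidic, so the C4 stereocentre is safe) to the non-enolisable aldehyde; the two new centres are removed in step 8, so the diastereomer mixture is carried on.

Step 8
Reactants: 15 (4R)-3-[hydroxy(pentamethoxyphenyl)methyl]-4-(2,4,6-trimethoxybenzyl)dihydrofuran-2(3H)-one
Product: 17 (R,E)-3-(pentamethoxybenzylidene)-4-(2,4,6-trimethoxybenzyl)dihydrofuran-2(3H)-one, via mesylate 16 (not isolated)
Conditions: MsCl, Et3N, CH2Cl2, 0 °C; DBU, 25 °C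
Reagents that add atoms: none
Why: Mesylation and E1cB β-elimination through 16 give the conjugated benzylidene lactone, expected mainly as the (E) isomer with the aryl group away from the lactone carbonyl; any (Z) isomer converges in step 9 and C4 is untouched.

Step 9
Reactants: 17 (R,E)-3-(pentamethoxybenzylidene)-4-(2,4,6-trimethoxybenzyl)dihydrofuran-2(3H)-one
Product: 18 (3S,4R)-3-(pentamethoxybenzyl)-4-(2,4,6-trimethoxybenzyl)dihydrofuran-2(3H)-one (cis-lactone)
Conditions: H2 (3 bar), Pd/C (10 wt%), EtOAc, 25 °C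
Reagents that add atoms: none
Why: Heterogeneous catalytic hydrogenation: syn addition of H2 to the exocyclic alkene from the ring face opposite the C4 benzyl group puts the new benzyl group cis to it and so sets C3 of the lactone (later C3' of the target) as (S).

Step 10
Reactants: 18 cis-lactone; 19 8-aminoquinoline
Product: 20 (2S,3R)-4-hydroxy-2-(pentamethoxybenzyl)-N-(quinolin-8-yl)-3-(2,4,6-trimethoxybenzyl)butanamide
Conditions: AlMe3 (2.5 equiv), 19 (2.5 equiv), CH2Cl2, 0 → 40 °C; aq. potassium sodium tartrate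
Reagents that add atoms: none
Why: Weinreb-type aminolysis of the γ-lactone by the dimethylaluminium amide made from AlMe3 and 19, a Lewis acidic and only weakly basic reagent that should leave the epimerisable α-centre of the cis-lactone intact.

Step 11
Reactants: 20 (2S,3R)-4-hydroxy-2-(pentamethoxybenzyl)-N-(quinolin-8-yl)-3-(2,4,6-trimethoxybenzyl)butanamide
Product: 23 (3S,4R)-3-(pentamethoxybenzyl)-1-(quinolin-8-yl)-4-(2,4,6-trimethoxybenzyl)pyrrolidine-2,5-dione (cis-imide), via aldehyde 21 (not isolated), via hydroxylactam 22 (not isolated)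
Conditions: nPr4N[RuO4] (10 mol%), NMO (4 equiv), 4 Å MS, CH2Cl2, 25 °C
Reagents that add atoms: none
Why: Ley–Griffith oxidation: the primary alcohol gives aldehyde 21, the neighbouring amide N–H adds to it in a 5-exo closure to hydroxylactam 22, and this N-acyl hemiaminal is oxidised to the imide under near-neutral conditions that should not epimerise the cis centres.

Step 12
Reactants: 23 cis-imide; 19 8-aminoquinoline
Product: 24 (2R,3S)-2-(2,4,6-trimethoxybenzyl)-3-(pentamethoxybenzyl)-N1,N4-di(quinolin-8-yl)butanediamide (pseudo-meso bis-amide)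
Conditions: AlMe3 (3 equiv), 19 (3 equiv), CH2Cl2, 0 → 25 °C; aq. potassium sodium tartrate
Reagents that add atoms: none
Why: Ring-opening aminolysis of the N-aryl imide by the same aluminium amide (Weinreb-type transamidation); attack at either imide carbonyl gives the same bis-amide, so no regiochemistry is at stake and the two centres keep their pseudo-meso relationship.

Step 13
Reactants: 24 pseudo-meso bis-amide; 25 4-iodoanisole (two equivalents consumed, used in excess)
Product: 28 (2R,3S)-2-[(S)-(4-methoxyphenyl)(2,4,6-trimethoxyphenyl)methyl]-3-[(R)-(4-methoxyphenyl)(pentamethoxyphenyl)methyl]-N1,N4-di(quinolin-8-yl)butanediamide, via C4-monoaryl bis-amide 26 (not isolated), via C4'-monoaryl bis-amide 27 (not isolated)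
Conditions: Pd(OAc)2 (20 mol%), AgOAc (4 equiv), (BnO)2PO2H (40 mol%), 25 (8 equiv), tAmOH, 110 °C, Ar
Reagents that add atoms: none
Why: Each amide, deprotonated and bound through both nitrogens to divalent palladium, directs a carboxylate-assisted concerted metalation–deprotonation of its own β-benzylic methylene to a five-membered palladacycle; oxidative addition of 25 gives tetravalent palladium, C–C reductive elimination occurs with retention at carbon, AgOAc takes up the iodide, and the cycle repeats at the second amide (via 26 or 27). The closest known reaction type is the 8-aminoquinoline-directed palladium-catalysed arylation of β-methylene C(sp3)–H bonds of α-branched carboxamides with aryl iodides. No ring is closed. C4 is controlled by C3 and C4' by C3': each palladacycle forms with its resident arene trans to the bulky α-substituent, and the anisyl group takes the place of palladium, which gives (4S) from (3R) and (4'R) from (3'S), the relationship that becomes 3,4-cis in each lactone. The step needs site selectivity and a single arylation per site: the only other β-hydrogens are the tertiary C3–H and C3'–H, which do not metalate, both ortho positions of each resident arene carry methoxy groups so no aryl C–H can compete, and the methines formed cannot react again.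

Step 14
Reactants: 28 twofold arylated bis-amide
Product: 30 (3R,4S,3'S,4'R)-5,5',6',7,7',8'-hexahydroxy-4,4'-bis(4-hydroxyphenyl)-[3,3'-bichromane]-2,2'-dione, via decaphenol bis-amide 29 (not isolated)
Conditions: BBr3 (30 equiv), CH2Cl2, −78 → 25 °C, Ar; H2O; then 1 M HCl/THF, 50 °C; ascorbic acid in work-up
Reagents that add atoms: none
Why: Lewis acid cleavage of all ten aryl methyl ethers, then acid-promoted intramolecular acyl transfer in which an ortho phenol of each resident arene (the two ortho positions of each ring are equivalent) attacks the protonated anilide carbonyl β to it in a six-membered lactonisation that expels 8-aminoquinoline, with no bond to a stereocentre broken so that all four centres are retained.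

Compound list
1 | 2,4,6-trimethoxybenzaldehyde | COc1cc(OC)c(C=O)c(OC)c1 | starting material
2 | diethyl succinate | CCOC(=O)CCC(=O)OCC | starting material
3 | ethyl 5-oxo-2-(2,4,6-trimethoxyphenyl)oxolane-3-carboxylate (paraconic ester, racemic diastereomer mixture) | CCOC(=O)C1CC(=O)OC1c1c(OC)cc(OC)cc1OC | intermediate
4 | (E)-3-(ethoxycarbonyl)-4-(2,4,6-trimethoxyphenyl)but-3-enoic acid | COc1cc(OC)c(/C=C(\CC(=O)O)C(=O)OCC)c(OC)c1 | intermediate
5 | (R)-3-(ethoxycarbonyl)-4-(2,4,6-trimethoxyphenyl)butanoic acid | COc1cc(OC)c(C[C@H](CC(=O)O)C(=O)OCC)c(OC)c1 | intermediate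
6 | (R)-4-hydroxy-3-(2,4,6-trimethoxybenzyl)butanoic acid (lithium salt in the flask) | COc1cc(OC)c(C[C@H](CC(=O)O)CO)c(OC)c1 | intermediate
7 | (R)-4-(2,4,6-trimethoxybenzyl)dihydrofuran-2(3H)-one | COc1cc(OC)c(C[C@H]2COC(=O)C2)c(OC)c1 | intermediate
8 | 2,6-dimethoxy-1,4-benzoquinone | COC1=CC(=O)C=C(OC)C1=O | starting material
9 | 3,5-dimethoxybenzene-1,2,4-triyl triacetate | CC(=O)Oc1cc(OC)c(OC(C)=O)c(OC)c1OC(C)=O | intermediate
10 | 3,5-dimethoxybenzene-1,2,4-triol (sodium phenoxide in the flask) | COc1cc(O)c(O)c(OC)c1O | intermediate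
11 | pentamethoxybenzene | COc1cc(OC)c(OC)c(OC)c1OC | intermediate
12 | (pentamethoxyphenyl)lithium | [Li]c1c(OC)c(OC)c(OC)c(OC)c1OC | intermediate
13 | 2,3,4,5,6-pentamethoxybenzaldehyde | COc1c(OC)c(OC)c(C=O)c(OC)c1OC | intermediate
14 | lithium enolate of lactone 7 | COc1cc(OC)c(C[C@H]2COC([O-])=C2)c(OC)c1.[Li+] | intermediate
15 | (4R)-3-[hydroxy(pentamethoxyphenyl)methyl]-4-(2,4,6-trimethoxybenzyl)dihydrofuran-2(3H)-one (mixture at C3 and at the carbinol carbon) | COc1cc(OC)c(C[C@H]2COC(=O)C2C(O)c2c(OC)c(OC)c(OC)c(OC)c2OC)c(OC)c1 | intermediate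
16 | methanesulfonate of 15 (same mixture) | COc1cc(OC)c(C[C@H]2COC(=O)C2C(OS(C)(=O)=O)c2c(OC)c(OC)c(OC)c(OC)c2OC)c(OC)c1 | intermediate
17 | (R,E)-3-(pentamethoxybenzylidene)-4-(2,4,6-trimethoxybenzyl)dihydrofuran-2(3H)-one | COc1cc(OC)c(C[C@H]2COC(=O)/C2=C/c2c(OC)c(OC)c(OC)c(OC)c2OC)c(OC)c1 | intermediate
18 | (3S,4R)-3-(pentamethoxybenzyl)-4-(2,4,6-trimethoxybenzyl)dihydrofuran-2(3H)-one (cis) | COc1cc(OC)c(C[C@H]2COC(=O)[C@H]2Cc2c(OC)c(OC)c(OC)c(OC)c2OC)c(OC)c1 | intermediate
19 | 8-aminoquinoline | Nc1cccc2cccnc12 | starting material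
20 | (2S,3R)-4-hydroxy-2-(pentamethoxybenzyl)-N-(quinolin-8-yl)-3-(2,4,6-trimethoxybenzyl)butanamide | COc1cc(OC)c(C[C@@H](CO)[C@H](Cc2c(OC)c(OC)c(OC)c(OC)c2OC)C(=O)Nc2cccc3cccnc23)c(OC)c1 | intermediate
21 | (2S,3R)-4-oxo-2-(pentamethoxybenzyl)-N-(quinolin-8-yl)-3-(2,4,6-trimethoxybenzyl)butanamide | COc1cc(OC)c(C[C@@H](C=O)[C@H](Cc2c(OC)c(OC)c(OC)c(OC)c2OC)C(=O)Nc2cccc3cccnc23)c(OC)c1 | intermediate
22 | (3S,4R)-5-hydroxy-3-(pentamethoxybenzyl)-1-(quinolin-8-yl)-4-(2,4,6-trimethoxybenzyl)pyrrolidin-2-one (C5 epimers) | COc1cc(OC)c(C[C@H]2C(O)N(c3cccc4cccnc34)C(=O)[C@H]2Cc2c(OC)c(OC)c(OC)c(OC)c2OC)c(OC)c1 | intermediate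
23 | (3S,4R)-3-(pentamethoxybenzyl)-1-(quinolin-8-yl)-4-(2,4,6-trimethoxybenzyl)pyrrolidine-2,5-dione (cis) | COc1cc(OC)c(C[C@H]2C(=O)N(c3cccc4cccnc34)C(=O)[C@H]2Cc2c(OC)c(OC)c(OC)c(OC)c2OC)c(OC)c1 | intermediate
24 | (2R,3S)-2-(2,4,6-trimethoxybenzyl)-3-(pentamethoxybenzyl)-N1,N4-di(quinolin-8-yl)butanediamide (pseudo-meso) | COc1cc(OC)c(C[C@@H](C(=O)Nc2cccc3cccnc23)[C@H](Cc2c(OC)c(OC)c(OC)c(OC)c2OC)C(=O)Nc2cccc3cccnc23)c(OC)c1 | intermediate
25 | 4-iodoanisole | COc1ccc(I)cc1 | starting material
26 | (2R,3S)-2-[(S)-(4-methoxyphenyl)(2,4,6-trimethoxyphenyl)methyl]-3-(pentamethoxybenzyl)-N1,N4-di(quinolin-8-yl)butanediamide | COc1cc(OC)c(c(OC)c1)[C@H](c1ccc(OC)cc1)[C@@H](C(=O)Nc1cccc2cccnc12)[C@H](Cc1c(OC)c(OC)c(OC)c(OC)c1OC)C(=O)Nc1cccc2cccnc12 | intermediate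
27 | (2R,3S)-3-[(R)-(4-methoxyphenyl)(pentamethoxyphenyl)methyl]-2-(2,4,6-trimethoxybenzyl)-N1,N4-di(quinolin-8-yl)butanediamide | COc1cc(OC)c(C[C@@H](C(=O)Nc2cccc3cccnc23)[C@H]([C@H](c2ccc(OC)cc2)c2c(OC)c(OC)c(OC)c(OC)c2OC)C(=O)Nc2cccc3cccnc23)c(OC)c1 | intermediate
28 | (2R,3S)-2-[(S)-(4-methoxyphenyl)(2,4,6-trimethoxyphenyl)methyl]-3-[(R)-(4-methoxyphenyl)(pentamethoxyphenyl)methyl]-N1,N4-di(quinolin-8-yl)butanediamide | COc1cc(OC)c(c(OC)c1)[C@H](c1ccc(OC)cc1)[C@@H](C(=O)Nc1cccc2cccnc12)[C@H]([C@H](c1ccc(OC)cc1)c1c(OC)c(OC)c(OC)c(OC)c1OC)C(=O)Nc1cccc2cccnc12 | intermediate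
29 | decaphenol of 28: (2R,3S)-2-[(S)-(4-hydroxyphenyl)(2,4,6-trihydroxyphenyl)methyl]-3-[(R)-(4-hydroxyphenyl)(pentahydroxyphenyl)methyl]-N1,N4-di(quinolin-8-yl)butanediamide | Oc1cc(O)c(c(O)c1)[C@H](c1ccc(O)cc1)[C@@H](C(=O)Nc1cccc2cccnc12)[C@H]([C@H](c1ccc(O)cc1)c1c(O)c(O)c(O)c(O)c1O)C(=O)Nc1cccc2cccnc12 | intermediate
30 | (3R,4S,3'S,4'R)-5,5',6',7,7',8'-hexahydroxy-4,4'-bis(4-hydroxyphenyl)-[3,3'-bichromane]-2,2'-dione | O=C1Oc2cc(O)cc(O)c2[C@H](c2ccc(O)cc2)[C@@H]1[C@H]1C(=O)Oc2c(O)c(O)c(O)c(O)c2[C@H]1c1ccc(O)cc1 | target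

Total step count: 14. Longest linear sequence: 11 steps (steps 1–3 and 7–14 from 1 and 2; the branch 4–6 followed by 7–14 from 8 is equally long).

Steps most likely to fail

Step 13. One palladium centre may be held by both amidates of the bis-amide and leave the cycle. Metalation at the doubly ortho-substituted benzylic methylenes may be slow. The bis-amide may close thermally to the imide with loss of one auxiliary. The fallback splits the twofold event into two single-site arylations, with only one directing amide present in the first. It sets out from 20 and comes back to the route at 27, one arylation before 28. Silylation of 20 (TBSCl, imidazole, DMF) gives the silyl ether F1. Arylation with 25 (Pd(OAc)2, AgOAc, tAmOH, 110 °C) at the only β-methylene gives the C4'-arylated silyl ether F2. Bu4NF gives the arylated hydroxy amide F3, and nPr4N[RuO4]/NMO closes it to the arylated imide F4. The aluminium amide from AlMe3 and 19 opens F4 to 27. A single arylation at C4 under the conditions of step 13, next to an amide that is now a hindered spectator, gives 28.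

Step 14. Acyl transfer from the hindered anilides to the phenols may stay incomplete. The acid may scramble C4 and C4' through reversible cleavage at the electron-rich diarylmethines. The tetrahydroxybenzene ring may be oxidised by air. The fallback removes the auxiliaries before the phenols are freed. It sets out from 28 and comes back at 30. Boc2O/DMAP in MeCN gives the bis(N-Boc) amide F5. LiOH/H2O2 in THF/H2O at 0 °C cleaves both activated amides to the diacid F6. BBr3 in CH2Cl2 at low temperature, then a mild aqueous quench, demethylates F6; the free acids lactonise onto the ortho phenols without strong acid or heat and give 30.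

Step 9. Hydrogen uptake at the hindered trisubstituted alkene may be sluggish, the facial selectivity may be poor, or the double bond may migrate into the ring on the catalyst. The fallback sets the C3 centre of the lactone by kinetic protonation of an enolate instead of by hydrogen delivery. It sets out from 17 and comes back at 18. Forced hydrogenation (H2 at higher pressure, Pd/C), then equilibration with DBU, gives the thermodynamically preferred trans-lactone F7. LiN(iPr)2 in THF at −78 °C gives its lithium enolate F8. Protonation at −78 °C with the bulky 2,6-di-tert-butyl-4-methylphenol, from the face opposite the C4 benzyl group, gives the cis-lactone 18.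

Further compounds
F1 | step 13 | (2S,3R)-4-(tert-butyldimethylsilyloxy)-2-(pentamethoxybenzyl)-N-(quinolin-8-yl)-3-(2,4,6-trimethoxybenzyl)butanamide | COc1cc(OC)c(C[C@@H](CO[Si](C)(C)C(C)(C)C)[C@H](Cc2c(OC)c(OC)c(OC)c(OC)c2OC)C(=O)Nc2cccc3cccnc23)c(OC)c1
F2 | step 13 | C4'-arylated silyl ether: (2S,3R)-4-(tert-butyldimethylsilyloxy)-2-[(R)-(4-methoxyphenyl)(pentamethoxyphenyl)methyl]-N-(quinolin-8-yl)-3-(2,4,6-trimethoxybenzyl)butanamide | COc1cc(OC)c(C[C@@H](CO[Si](C)(C)C(C)(C)C)[C@H]([C@H](c2ccc(OC)cc2)c2c(OC)c(OC)c(OC)c(OC)c2OC)C(=O)Nc2cccc3cccnc23)c(OC)c1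
F3 | step 13 | (2S,3R)-4-hydroxy-2-[(R)-(4-methoxyphenyl)(pentamethoxyphenyl)methyl]-N-(quinolin-8-yl)-3-(2,4,6-trimethoxybenzyl)butanamide | COc1cc(OC)c(C[C@@H](CO)[C@H]([C@H](c2ccc(OC)cc2)c2c(OC)c(OC)c(OC)c(OC)c2OC)C(=O)Nc2cccc3cccnc23)c(OC)c1
F4 | step 13 | cis-3-[(R)-(4-methoxyphenyl)(pentamethoxyphenyl)methyl]-1-(quinolin-8-yl)-4-(2,4,6-trimethoxybenzyl)pyrrolidine-2,5-dione | COc1cc(OC)c(C[C@H]2C(=O)N(c3cccc4cccnc34)C(=O)[C@H]2[C@H](c2ccc(OC)cc2)c2c(OC)c(OC)c(OC)c(OC)c2OC)c(OC)c1
F5 | step 14 | bis(N-Boc) derivative of 28 | COc1cc(OC)c(c(OC)c1)[C@H](c1ccc(OC)cc1)[C@@H](C(=O)N(C(=O)OC(C)(C)C)c1cccc2cccnc12)[C@H]([C@H](c1ccc(OC)cc1)c1c(OC)c(OC)c(OC)c(OC)c1OC)C(=O)N(C(=O)OC(C)(C)C)c1cccc2cccnc12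
F6 | step 14 | (2R,3S)-2-[(S)-(4-methoxyphenyl)(2,4,6-trimethoxyphenyl)methyl]-3-[(R)-(4-methoxyphenyl)(pentamethoxyphenyl)methyl]butanedioic acid | COc1cc(OC)c(c(OC)c1)[C@H](c1ccc(OC)cc1)[C@@H](C(=O)O)[C@H]([C@H](c1ccc(OC)cc1)c1c(OC)c(OC)c(OC)c(OC)c1OC)C(=O)O
F7 | step 9 | (3R,4R)-3-(pentamethoxybenzyl)-4-(2,4,6-trimethoxybenzyl)dihydrofuran-2(3H)-one (trans) | COc1cc(OC)c(C[C@H]2COC(=O)[C@@H]2Cc2c(OC)c(OC)c(OC)c(OC)c2OC)c(OC)c1
F8 | step 9 | lithium enolate of the dibenzyl lactone | COc1cc(OC)c(C[C@H]2COC([O-])=C2Cc2c(OC)c(OC)c(OC)c(OC)c2OC)c(OC)c1.[Li+]
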